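**Plan**

- Numbering (germacrane): ring C1–C10 with C1=C10 (E) and C4=C5 (Z by CIP, trans within the ring); C14 methyl on C10, C15 oxymethyl on C4, OH on C6, isopropyl on C7, OAc on C8. The enabling feature: C5 is the unsubstituted sp2 terminus of C4=C5, cis to C15–O, and C6 is the adjacent allylic carbinol of the ten-membered ring, so C5–C6 is an alkenyl–carbinol bond.
- Cuts, in retrosynthetic order: C15–O angelate and silyl ether; ring bond C5–C6 (alkenyl iodide plus aldehyde, Nozaki–Hiyama–Kishi); C7–C8 (syn aldol); C3–C4 (carbomagnesiation of propargyl alcohol); C1–C2 and C10–C14 (carboalumination, oxirane opening).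
- Forward: the chain C8→C5 is grown linearly from a butynyl silyl ether, the C6–C7 unit is added by aldol, the only ring is closed last at C5–C6, then the C15 ester is set.
- Stereochemistry: C1=C10 (E) from syn-carboalumination; C4=C5 from chelation-controlled anti-carbomagnesiation; C7 and C8 from the (R)-benzyloxazolidinone aldol; C6 from substrate control in the ring closure (Felkin–Anh with isopropyl as the large group, 1,3-anti to the C8 acetate).

Key step: step 11

Assumption: 1, 2, 7, 15 and 24 are taken as purchasable, and the C7 isopropyl group is taken to act as the largest α-substituent in the ring-closing transition state.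

**Route**

Step 1
Reactants: 1 tert-butyl(but-3-yn-1-yloxy)dimethylsilane; 2 oxirane
Product: 5 (3E)-6-{[tert-butyl(dimethyl)silyl]oxy}-4-methylhex-3-en-1-ol, via alkenylalane 3 (not isolated), via lithium alanate 4 (not isolated)
Conditions: AlMe3 (2.5 equiv), Cp2ZrCl2 (25 mol %), CH2Cl2, 0 °C → rt; evaporate; n-BuLi (1.0 equiv), hexane, 0 °C; 2 (3 equiv), THF, −30 °C → rt; aq. KNaC4H4O6
Reagents that add atoms: trimethylaluminium, C[Al](C)C
Why: Negishi zirconium-catalysed carboalumination adds CH3 and Al syn across the terminal alkyne (CH3 to C10, Al to C1), and the derived alkenylalanate opens oxirane with retention, so the C1=C10 (E) geometry is fixed here.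

Step 2
Reactants: 5 (3E)-6-{[tert-butyl(dimethyl)silyl]oxy}-4-methylhex-3-en-1-ol
Product: 6 {[(3E)-6-bromo-3-methylhex-3-en-1-yl]oxy}(tert-butyl)dimethylsilane
Conditions: CBr4 (1.2 equiv), PPh3 (1.25 equiv), CH2Cl2, 0 °C
Reagents that add atoms: tetrabromomethane, BrC(Br)(Br)Br
Why: Appel bromination displaces the primary oxyphosphonium by SN2 and leaves the silyl ether and the homoallylic alkene untouched.

Step 3
Reactants: 6 {[(3E)-6-bromo-3-methylhex-3-en-1-yl]oxy}(tert-butyl)dimethylsilane; 7 prop-2-yn-1-ol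
Product: 11 (5E)-8-{[tert-butyl(dimethyl)silyl]oxy}-2-[(Z)-iodomethylidene]-6-methyloct-5-en-1-ol, via alkylmagnesium bromide 8 (not isolated), via chloromagnesium alkoxide 9 (not isolated), via alkenylmagnesium bromide 10 (not isolated)
Conditions: 6, Mg, THF, rt → 40 °C; separately 7 (1.1 equiv), i-PrMgCl (1.1 equiv), THF, 0 °C; combine, CuI (15 mol %), −10 °C → rt; I2 (1.4 equiv), −30 → 0 °C; aq. NH4Cl, Na2S2O3
Reagents that add atoms: iodine, II
Why: Copper-catalysed carbomagnesiation of the propargylic alkoxide is anti and chelation-controlled (alkyl to C4, magnesium on C5 in a five-membered chelate cis to the CH2O group), and iodinolysis with retention gives the (Z)-iodoalkene that fixes the C4=C5 geometry.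

Step 4
Reactants: 11 (5E)-8-{[tert-butyl(dimethyl)silyl]oxy}-2-[(Z)-iodomethylidene]-6-methyloct-5-en-1-ol
Product: 12 tert-butyl{[(2Z,5E)-8-{[tert-butyl(dimethyl)silyl]oxy}-2-(iodomethylidene)-6-methyloct-5-en-1-yl]oxy}diphenylsilane
Conditions: TBDPSCl (1.2 equiv), imidazole (2 equiv), CH2Cl2, 0 °C → rt
Reagents that add atoms: tert-butyl(chloro)diphenylsilane, CC(C)(C)[Si](Cl)(c1ccccc1)c1ccccc1
Why: Imidazole-mediated silylation of the primary allylic alcohol installs a silyl ether that should outlast the acid used next on the TBS ether.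

Step 5
Reactants: 12 tert-butyl{[(2Z,5E)-8-{[tert-butyl(dimethyl)silyl]oxy}-2-(iodomethylidene)-6-methyloct-5-en-1-yl]oxy}diphenylsilane
Product: 13 (3E,7Z)-7-({[tert-butyl(diphenyl)silyl]oxy}methyl)-8-iodo-3-methylocta-3,7-dien-1-ol
Conditions: camphorsulfonic acid (10 mol %), MeOH–CH2Cl2 (1:1), 0 °C
Reagents that add atoms: none
Why: Acid-catalysed methanolysis cleaves the primary TBS ether far faster than the bulkier TBDPS ether, a standard selective desilylation.

Step 6
Reactants: 13 (3E,7Z)-7-({[tert-butyl(diphenyl)silyl]oxy}methyl)-8-iodo-3-methylocta-3,7-dien-1-ol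
Product: 14 (3E,7Z)-7-({[tert-butyl(diphenyl)silyl]oxy}methyl)-8-iodo-3-methylocta-3,7-dienal
Conditions: DMP (1,1,1-triacetoxy-1,1-dihydro-1,2-benziodoxol-3(1H)-one, 1.3 equiv), NaHCO3 (3 equiv), CH2Cl2, 0 °C → rt; cold aq. Na2S2O3/NaHCO3; used at once without chromatography
Reagents that add atoms: none
Why: Buffered hypervalent-iodine oxidation of the primary alcohol needs neither strong acid nor amine base, which should keep the β,γ-alkene (C10=C1) from moving into conjugation with the new C8 aldehyde.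

Step 7
Reactants: 14 (3E,7Z)-7-({[tert-butyl(diphenyl)silyl]oxy}methyl)-8-iodo-3-methylocta-3,7-dienal; 15 (4R)-4-benzyl-3-(3-methylbutanoyl)-1,3-oxazolidin-2-one
Product: 17 (4R)-4-benzyl-3-[(2R,3S,5E,9Z)-9-({[tert-butyl(diphenyl)silyl]oxy}methyl)-3-hydroxy-10-iodo-5-methyl-2-(propan-2-yl)deca-5,9-dienoyl]-1,3-oxazolidin-2-one, via boron enolate 16 (not isolated)
Conditions: 15 (1.2 equiv), Bu2BOTf (1.3 equiv), Et3N (1.5 equiv), CH2Cl2, −78 → 0 °C; 14, −78 → −10 °C; pH 7 buffer, MeOH, 30 % H2O2, 0 °C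
Reagents that add atoms: none
Why: Evans syn aldol: the (Z)-boron enolate reacts through a closed Zimmerman–Traxler chair on the enolate face remote from the benzyl group of the (R)-auxiliary, which sets C7 and C8 as (2R,3S) with isopropyl and hydroxyl syn.

Step 8
Reactants: 17 (4R)-4-benzyl-3-[(2R,3S,5E,9Z)-9-({[tert-butyl(diphenyl)silyl]oxy}methyl)-3-hydroxy-10-iodo-5-methyl-2-(propan-2-yl)deca-5,9-dienoyl]-1,3-oxazolidin-2-one
Product: 18 (2R,3S,5E,9Z)-9-({[tert-butyl(diphenyl)silyl]oxy}methyl)-3-hydroxy-10-iodo-N-methoxy-N,5-dimethyl-2-(propan-2-yl)deca-5,9-dienamide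
Conditions: MeNH(OMe)·HCl (3 equiv), AlMe3 (3 equiv), CH2Cl2, −20 → 0 °C; aq. KNaC4H4O6
Reagents that add atoms: N,O-dimethylhydroxylamine hydrochloride, CNOC.Cl
Why: Aluminium amide transamination of a β-hydroxy imide, in which the C8 aluminium alkoxide directs the amide to the exocyclic carbonyl, releases the auxiliary and leaves C7 untouched.

Step 9
Reactants: 18 (2R,3S,5E,9Z)-9-({[tert-butyl(diphenyl)silyl]oxy}methyl)-3-hydroxy-10-iodo-N-methoxy-N,5-dimethyl-2-(propan-2-yl)deca-5,9-dienamide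
Product: 19 (2R,3S,5E,9Z)-3-acetoxy-9-({[tert-butyl(diphenyl)silyl]oxy}methyl)-10-iodo-N-methoxy-N,5-dimethyl-2-(propan-2-yl)deca-5,9-dienamide
Conditions: Ac2O (3 equiv), DMAP (10 mol %), pyridine, CH2Cl2, rt
Reagents that add atoms: acetic anhydride, CC(=O)OC(C)=O
Why: DMAP-catalysed acetylation of the only free hydroxyl puts the C8 acetate in place before any second hydroxyl exists, and the amide α-proton is not acidic enough for β-elimination under these conditions.

Step 10
Reactants: 19 (2R,3S,5E,9Z)-3-acetoxy-9-({[tert-butyl(diphenyl)silyl]oxy}methyl)-10-iodo-N-methoxy-N,5-dimethyl-2-(propan-2-yl)deca-5,9-dienamide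
Product: 20 (2R,3S,5E,9Z)-3-acetoxy-9-({[tert-butyl(diphenyl)silyl]oxy}methyl)-10-iodo-5-methyl-2-(propan-2-yl)deca-5,9-dienal
Conditions: Cp2Zr(H)Cl (1.6 equiv), THF, rt, 20 min; wet silica
Reagents that add atoms: none
Why: Hydrozirconation of the amide carbonyl gives a zirconium hemiaminal that releases the aldehyde only on work-up, a known chemoselective amide-to-aldehyde reduction that spares esters, so C6 reaches the aldehyde level under neutral conditions that should neither epimerise C7 nor eliminate the C8 acetate.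

Step 11
Reactants: 20 (2R,3S,5E,9Z)-3-acetoxy-9-({[tert-butyl(diphenyl)silyl]oxy}methyl)-10-iodo-5-methyl-2-(propan-2-yl)deca-5,9-dienal
Product: 22 (1(10)E,4Z,6S,7S,8S)-8-acetoxy-15-[(tert-butyldiphenylsilyl)oxy]germacra-1(10),4-dien-6-ol, via alkenylchromium dichloride 21 (not isolated)
Conditions: CrCl2 (12 equiv), NiCl2 (3 mol %), degassed DMSO–THF (3:1), rt, 20 added over 12 h to 1 mM; aq. NH4Cl
Reagents that add atoms: none
Why: Zerovalent nickel formed from NiCl2 and CrCl2 inserts into the C5–I bond with retention, transmetalation to trivalent chromium gives alkenylchromium 21, and this adds to the C6 aldehyde of the same chain, which is the Nozaki–Hiyama–Kishi reaction in its macrocyclising form, known for medium and large carbocyclic allylic alcohols. The ten-membered ring C1–C10 closes in a 10-exo-trig mode, with the two trisubstituted alkenes C1=C10 and C4=C5 already in place to stiffen the chain. The new stereocentre C6 is controlled by C7: with the isopropyl group anti to the incoming C5 (Felkin–Anh) and C8 gauche, the (6S) alcohol should result, 1,3-anti to the C8 acetate, while A(1,3) strain with the cis C15 oxymethyl keeps the aldehyde hydrogen and not the chromium-bound oxygen in the plane of C4=C5. The step needs cyclisation over oligomerisation (slow addition at millimolar concentration), addition to the aldehyde and not to the acetate (organochromium species do not add to esters), and retention of the C4=C5 geometry (alkenylchromium species are configurationally stable).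

Step 12
Reactants: 22 (1(10)E,4Z,6S,7S,8S)-8-acetoxy-15-[(tert-butyldiphenylsilyl)oxy]germacra-1(10),4-dien-6-ol
Product: 23 (1(10)E,4Z,6S,7S,8S)-8-acetoxygermacra-1(10),4-diene-6,15-diol
Conditions: Bu4NF (3 equiv), AcOH (3 equiv), THF, 0 °C → rt
Reagents that add atoms: none
Why: Fluoride-mediated desilylation buffered with acetic acid stays near neutral, so neither base-induced migration of the C8 acetate to O6 nor acid-induced transannular cyclisation of the 1(10),4-diene should occur.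

Step 13
Reactants: 23 (1(10)E,4Z,6S,7S,8S)-8-acetoxygermacra-1(10),4-diene-6,15-diol; 24 (2Z)-2-methylbut-2-enoic acid
Product: 26 (1(10)E,4Z,6S,7S,8S)-8-acetoxy-6-hydroxygermacra-1(10),4-dien-15-yl (2Z)-2-methylbut-2-enoate, via mixed anhydride 25 (not isolated)
Conditions: 24 (1.5 equiv), 2,4,6-trichlorobenzoyl chloride (1.5 equiv), Et3N (3 equiv), toluene, rt, 2 h; then 23, rt → 40 °C (no DMAP)
Reagents that add atoms: none
Why: Yamaguchi-type mixed-anhydride esterification without a nucleophilic catalyst transfers the angeloyl group without Z-to-E isomerisation, and the primary allylic C15 hydroxyl should react well ahead of the C6 hydroxyl, which is secondary and flanked by the C7 isopropyl group.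

**Compound list**

1 | tert-butyl(but-3-yn-1-yloxy)dimethylsilane | C#CCCO[Si](C)(C)C(C)(C)C | starting material
2 | oxirane | C1CO1 | starting material
3 | [(1E)-4-{[tert-butyl(dimethyl)silyl]oxy}-2-methylbut-1-en-1-yl]dimethylalane | C[Al](C)/C=C(\C)CCO[Si](C)(C)C(C)(C)C | intermediate
4 | lithium butyl[(1E)-4-{[tert-butyl(dimethyl)silyl]oxy}-2-methylbut-1-en-1-yl]dimethylalanate | [Li+].CCCC[Al-](C)(C)/C=C(\C)CCO[Si](C)(C)C(C)(C)C | intermediate
5 | (3E)-6-{[tert-butyl(dimethyl)silyl]oxy}-4-methylhex-3-en-1-ol | OCC/C=C(\C)CCO[Si](C)(C)C(C)(C)C | intermediate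
6 | {[(3E)-6-bromo-3-methylhex-3-en-1-yl]oxy}(tert-butyl)dimethylsilane | BrCC/C=C(\C)CCO[Si](C)(C)C(C)(C)C | intermediate
7 | prop-2-yn-1-ol | C#CCO | starting material
8 | [(3E)-6-{[tert-butyl(dimethyl)silyl]oxy}-4-methylhex-3-en-1-yl]magnesium bromide | Br[Mg]CC/C=C(\C)CCO[Si](C)(C)C(C)(C)C | intermediate
9 | chloromagnesium prop-2-yn-1-olate | C#CCO[Mg]Cl | intermediate
10 | bromo[(1Z,5E)-8-{[tert-butyl(dimethyl)silyl]oxy}-2-{[(chloromagnesio)oxy]methyl}-6-methylocta-1,5-dien-1-yl]magnesium | Br[Mg]/C=C(\CO[Mg]Cl)CC/C=C(\C)CCO[Si](C)(C)C(C)(C)C | intermediate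
11 | (5E)-8-{[tert-butyl(dimethyl)silyl]oxy}-2-[(Z)-iodomethylidene]-6-methyloct-5-en-1-ol | I/C=C(\CO)CC/C=C(\C)CCO[Si](C)(C)C(C)(C)C | intermediate
12 | tert-butyl{[(2Z,5E)-8-{[tert-butyl(dimethyl)silyl]oxy}-2-(iodomethylidene)-6-methyloct-5-en-1-yl]oxy}diphenylsilane | I/C=C(\CO[Si](c1ccccc1)(c1ccccc1)C(C)(C)C)CC/C=C(\C)CCO[Si](C)(C)C(C)(C)C | intermediate
13 | (3E,7Z)-7-({[tert-butyl(diphenyl)silyl]oxy}methyl)-8-iodo-3-methylocta-3,7-dien-1-ol | I/C=C(\CO[Si](c1ccccc1)(c1ccccc1)C(C)(C)C)CC/C=C(\C)CCO | intermediate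
14 | (3E,7Z)-7-({[tert-butyl(diphenyl)silyl]oxy}methyl)-8-iodo-3-methylocta-3,7-dienal | I/C=C(\CO[Si](c1ccccc1)(c1ccccc1)C(C)(C)C)CC/C=C(\C)CC=O | intermediate
15 | (4R)-4-benzyl-3-(3-methylbutanoyl)-1,3-oxazolidin-2-one | CC(C)CC(=O)N1[C@H](Cc2ccccc2)COC1=O | starting material
16 | dibutylboron (Z)-enolate of 15 | CC(C)/C=C(\OB(CCCC)CCCC)N1[C@H](Cc2ccccc2)COC1=O | intermediate
17 | (4R)-4-benzyl-3-[(2R,3S,5E,9Z)-9-({[tert-butyl(diphenyl)silyl]oxy}methyl)-3-hydroxy-10-iodo-5-methyl-2-(propan-2-yl)deca-5,9-dienoyl]-1,3-oxazolidin-2-one | CC(C)[C@@H](C(=O)N1[C@H](Cc2ccccc2)COC1=O)[C@@H](O)C/C(C)=C/CC/C(CO[Si](c1ccccc1)(c1ccccc1)C(C)(C)C)=C/I | intermediate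
18 | (2R,3S,5E,9Z)-9-({[tert-butyl(diphenyl)silyl]oxy}methyl)-3-hydroxy-10-iodo-N-methoxy-N,5-dimethyl-2-(propan-2-yl)deca-5,9-dienamide | CC(C)[C@@H](C(=O)N(C)OC)[C@@H](O)C/C(C)=C/CC/C(CO[Si](c1ccccc1)(c1ccccc1)C(C)(C)C)=C/I | intermediate
19 | (2R,3S,5E,9Z)-3-acetoxy-9-({[tert-butyl(diphenyl)silyl]oxy}methyl)-10-iodo-N-methoxy-N,5-dimethyl-2-(propan-2-yl)deca-5,9-dienamide | CC(C)[C@@H](C(=O)N(C)OC)[C@@H](OC(C)=O)C/C(C)=C/CC/C(CO[Si](c1ccccc1)(c1ccccc1)C(C)(C)C)=C/I | intermediate
20 | (2R,3S,5E,9Z)-3-acetoxy-9-({[tert-butyl(diphenyl)silyl]oxy}methyl)-10-iodo-5-methyl-2-(propan-2-yl)deca-5,9-dienal | CC(C)[C@@H](C=O)[C@@H](OC(C)=O)C/C(C)=C/CC/C(CO[Si](c1ccccc1)(c1ccccc1)C(C)(C)C)=C/I | intermediate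
21 | (Z)-alkenylchromium dichloride derived from 20 (Cr in place of I on C5) | CC(C)[C@@H](C=O)[C@@H](OC(C)=O)C/C(C)=C/CC/C(CO[Si](c1ccccc1)(c1ccccc1)C(C)(C)C)=C/[Cr](Cl)Cl | intermediate
22 | (1(10)E,4Z,6S,7S,8S)-8-acetoxy-15-[(tert-butyldiphenylsilyl)oxy]germacra-1(10),4-dien-6-ol | CC(C)(C)[Si](c1ccccc1)(c2ccccc2)OC/C3=C\[C@H](O)[C@H](C(C)C)[C@@H](OC(C)=O)C/C(C)=C/CC3 | intermediate
23 | (1(10)E,4Z,6S,7S,8S)-8-acetoxygermacra-1(10),4-diene-6,15-diol | OC/C1=C\[C@H](O)[C@H](C(C)C)[C@@H](OC(C)=O)C/C(C)=C/CC1 | intermediate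
24 | (2Z)-2-methylbut-2-enoic acid (angelic acid) | C/C=C(/C)C(=O)O | starting material
25 | (2Z)-2-methylbut-2-enoic 2,4,6-trichlorobenzoic anhydride | C/C=C(/C)C(=O)OC(=O)c1c(Cl)cc(Cl)cc1Cl | intermediate
26 | [(1Z,3S,4S,5S,7E)-5-acetoxy-3-hydroxy-7-methyl-4-(propan-2-yl)cyclodeca-1,7-dien-1-yl]methyl (2Z)-2-methylbut-2-enoate | C/C=C(/C)C(=O)OC/C1=C\[C@H](O)[C@H](C(C)C)[C@@H](OC(C)=O)C/C(C)=C/CC1 | target

**Totals and risks**

Total step count: 13. Longest linear sequence: 13 steps (from 1).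

Steps most likely to fail:

1. Step 11. The ring closure may show poor facial selectivity at C6, because the ten-membered transition state need not follow the acyclic Felkin–Anh preference, and would then give the C6 epimer or a mixture. The fallback sets out from 22 (as either epimer or the mixture) and comes back to 22 as the single (6S) isomer. Methanolysis of the C8 acetate (K2CO3, MeOH, 0 °C) should give the C6-epimeric 6,8-diol F1. MnO2 (CH2Cl2, rt) should oxidise only the allylic C6 hydroxyl and give the β-hydroxy enone F2. An Evans–Tishchenko reduction (acetaldehyde, SmI2 20 mol %, THF, −10 °C) should then pass hydride from the C8 hemiacetal to C6 through a six-membered chair, which sets C6 1,3-anti to O8 and leaves the acetyl group on O8, that is 22.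

2. Step 10. The hydride may be consumed by competing reduction at the acetate or the iodoalkene or by hydrozirconation of an alkene, or the hindered amide may be reduced incompletely. The fallback sets out from 17 and comes back at 20 by protecting-group chemistry. LiBH4 (THF, MeOH 1 equiv, 0 °C) should cleave the auxiliary reductively to the 1,3-diol F3. Et3SiCl and imidazole (CH2Cl2, −20 °C) should silylate only the primary hydroxyl and give the triethylsilyl ether F4. Ac2O, DMAP and pyridine should give the acetate F5. Camphorsulfonic acid (cat.) in MeOH at −10 °C should remove the primary triethylsilyl group ahead of the TBDPS group and give the primary alcohol F6. Buffered DMP oxidation of F6 gives 20.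

3. Step 8. The aluminium amide may attack the ring carbonyl of the oxazolidinone (endocyclic cleavage), or the hindered α-isopropyl adduct may undergo retro-aldol fragmentation. The fallback sets out from 17 and comes back at 18 by hydrolysis and amide coupling. LiOH and H2O2 (THF–H2O, 0 °C) should cleave the exocyclic acyl group selectively to the β-hydroxy acid F7. Coupling of F7 with MeNH(OMe)·HCl (EDC·HCl, HOBt, i-Pr2NEt, CH2Cl2) gives 18.

**Further compounds**

F1 | step 11 | 15-[(tert-butyldiphenylsilyl)oxy]germacra-1(10),4-diene-6,8-diol (C6 epimers; C7 and C8 as in 22) | CC(C)(C)[Si](c1ccccc1)(c1ccccc1)OC/C1=C\C(O)[C@H](C(C)C)[C@@H](O)C/C(C)=C/CC1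
F2 | step 11 | 15-[(tert-butyldiphenylsilyl)oxy]-8-hydroxygermacra-1(10),4-dien-6-one (C7 and C8 as in 22) | CC(C)(C)[Si](c1ccccc1)(c1ccccc1)OC/C1=C\C(=O)[C@H](C(C)C)[C@@H](O)C/C(C)=C/CC1
F3 | step 10 | (2S,3S,5E,9Z)-9-({[tert-butyl(diphenyl)silyl]oxy}methyl)-10-iodo-5-methyl-2-(propan-2-yl)deca-5,9-diene-1,3-diol | CC(C)[C@@H](CO)[C@@H](O)C/C(C)=C/CC/C(CO[Si](c1ccccc1)(c1ccccc1)C(C)(C)C)=C/I
F4 | step 10 | 1-O-triethylsilyl ether of F3 | CC(C)[C@@H](CO[Si](CC)(CC)CC)[C@@H](O)C/C(C)=C/CC/C(CO[Si](c1ccccc1)(c1ccccc1)C(C)(C)C)=C/I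
F5 | step 10 | 3-O-acetate of F4 | CC(C)[C@@H](CO[Si](CC)(CC)CC)[C@@H](OC(C)=O)C/C(C)=C/CC/C(CO[Si](c1ccccc1)(c1ccccc1)C(C)(C)C)=C/I
F6 | step 10 | (2S,3S,5E,9Z)-9-({[tert-butyl(diphenyl)silyl]oxy}methyl)-1-hydroxy-10-iodo-5-methyl-2-(propan-2-yl)deca-5,9-dien-3-yl acetate | CC(C)[C@@H](CO)[C@@H](OC(C)=O)C/C(C)=C/CC/C(CO[Si](c1ccccc1)(c1ccccc1)C(C)(C)C)=C/I
F7 | step 8 | (2R,3S,5E,9Z)-9-({[tert-butyl(diphenyl)silyl]oxy}methyl)-3-hydroxy-10-iodo-5-methyl-2-(propan-2-yl)deca-5,9-dienoic acid | CC(C)[C@@H](C(=O)O)[C@@H](O)C/C(C)=C/CC/C(CO[Si](c1ccccc1)(c1ccccc1)C(C)(C)C)=C/I
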